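Both indoles are disconnected at N1–C7a and C3–C3a. In each, the nitrogen and C3 are bonded to the two ring-fusion carbons C7a and C3a of a benzo ring whose other four positions carry only hydrogen, which is exactly what benzyne delivers. A single twofold aryne annulation therefore forges four bonds and both indole five-membered rings on the fully substituted pyrrole. Its substrate is the N-SEM methyl 5-acetylpyrrole-2-carboxylate bearing C(=O)CH2NHTs chains at C3 and C4. It is built from the 3,4-dibromide by vinyl ether cross-coupling, bromohydration and alkylation of a Boc-capped sulfonamide, which cannot dialkylate or bridge the two arms.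

Key step: step 8

Remark: the target has no stereocentre, and tert-butyl tosylcarbamate is assumed to be purchased as the nitrogen source for the two side chains.

Step 1
Reactants: 1 methyl 1H-pyrrole-2-carboxylate
Product: 2 methyl 5-acetyl-1H-pyrrole-2-carboxylate
Conditions: Ac2O, BF3·OEt2, ClCH2CH2Cl, 0 °C → rt
Reagents that add atoms: acetic anhydride, CC(=O)OC(C)=O
Why: Friedel–Crafts acylation in which a weak Lewis acid leaves the ester uncomplexed, so the innate α-reactivity of the pyrrole should place the acetyl group at C5, whereas a strong Lewis acid such as AlCl3 would divert it to C4.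

Step 2
Reactants: 2 methyl 5-acetyl-1H-pyrrole-2-carboxylate
Product: 3 methyl 5-acetyl-3,4-dibromo-1H-pyrrole-2-carboxylate
Conditions: NBS (2.2 equiv), DMF, 0 → 40 °C
Reagents that add atoms: N-bromosuccinimide, O=C1CCC(=O)N1Br
Why: Electrophilic aromatic bromination at C3 and C4, the only unsubstituted ring carbons, under polar acid-free conditions in which the NH-pyrrole ring should react faster than the acetyl methyl group can enolize.

Step 3
Reactants: 3 methyl 5-acetyl-3,4-dibromo-1H-pyrrole-2-carboxylate
Product: 4 methyl 5-acetyl-3,4-dibromo-1-[2-(trimethylsilyl)ethoxymethyl]pyrrole-2-carboxylate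
Conditions: NaH (1.1 equiv), SEMCl, DMF, 0 °C → rt
Reagents that add atoms: 2-(trimethylsilyl)ethoxymethyl chloride, C[Si](C)(C)CCOCCl
Why: N-alkylation of the sodium pyrrolide (the N–H flanked by two carbonyl groups is by far the most acidic site) by the reactive chloromethyl ether, which installs the group that later keeps benzyne away from the pyrrole nitrogen.

Step 4
Reactants: 4 methyl 5-acetyl-3,4-dibromo-1-[2-(trimethylsilyl)ethoxymethyl]pyrrole-2-carboxylate; 5 tributyl(1-ethoxyvinyl)stannane (2.6 equiv)
Product: 6 methyl 5-acetyl-3,4-bis(1-ethoxyvinyl)-1-[2-(trimethylsilyl)ethoxymethyl]pyrrole-2-carboxylate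
Conditions: Pd(PPh3)4 (10 mol %), CuI (20 mol %), 1,4-dioxane, 100 °C; filtration through Et3N-deactivated silica
Reagents that add atoms: none
Why: Twofold Stille coupling in which the small 1-ethoxyvinyl group should transfer readily to the electron-poor heteroaryl bromides, CuI speeding transmetalation at the crowded C3 and C4, while the neutral medium leaves ketone, ester and SEM group alone.

Step 5
Reactants: 6 methyl 5-acetyl-3,4-bis(1-ethoxyvinyl)-1-[2-(trimethylsilyl)ethoxymethyl]pyrrole-2-carboxylate
Product: 7 methyl 5-acetyl-3,4-bis(bromoacetyl)-1-[2-(trimethylsilyl)ethoxymethyl]pyrrole-2-carboxylate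
Conditions: NBS (2.1 equiv), THF–H2O (4:1), 0 °C
Reagents that add atoms: N-bromosuccinimide, O=C1CCC(=O)N1Br; water, O
Why: Bromohydration of an enol ether, in which each electron-rich alkene takes up electrophilic bromine, water captures the oxocarbenium ion and the hemiketal collapses to the bromomethyl ketone, so only the two masked arms are brominated and the free 5-acetyl group stays a methyl ketone.

Step 6
Reactants: 7 methyl 5-acetyl-3,4-bis(bromoacetyl)-1-[2-(trimethylsilyl)ethoxymethyl]pyrrole-2-carboxylate; 8 tert-butyl tosylcarbamate (2.3 equiv)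
Product: 9 methyl 5-acetyl-3,4-bis[N-(tert-butoxycarbonyl)-N-(4-methylphenylsulfonyl)glycyl]-1-[2-(trimethylsilyl)ethoxymethyl]pyrrole-2-carboxylate
Conditions: 8 premixed with K2CO3 in DMF, then 7, 0 °C → rt
Reagents that add atoms: none
Why: Gabriel-type SN2 displacement at the activated α-bromoketones by the weakly basic potassium salt of the N-Boc sulfonamide, whose Boc cap leaves no N–H after one alkylation, so neither dialkylation nor bridging of the neighbouring arms into a seven-membered ring can occur.

Step 7
Reactants: 9 methyl 5-acetyl-3,4-bis[N-(tert-butoxycarbonyl)-N-(4-methylphenylsulfonyl)glycyl]-1-[2-(trimethylsilyl)ethoxymethyl]pyrrole-2-carboxylate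
Product: 10 methyl 5-acetyl-3,4-bis[N-(4-methylphenylsulfonyl)glycyl]-1-[2-(trimethylsilyl)ethoxymethyl]pyrrole-2-carboxylate
Conditions: CF3CO2H–CH2Cl2 (1:4), 0 °C → rt, short reaction time
Reagents that add atoms: none
Why: Acidolysis of a tert-butyl carbamate (loss of the tert-butyl cation, then decarboxylation), which is fast on a sulfonamide nitrogen, so brief exposure to dilute acid should leave the N-SEM group of the electron-poor pyrrole intact.

Step 8
Reactants: 10 methyl 5-acetyl-3,4-bis[N-(4-methylphenylsulfonyl)glycyl]-1-[2-(trimethylsilyl)ethoxymethyl]pyrrole-2-carboxylate; 11 2-(trimethylsilyl)phenyl trifluoromethanesulfonate (3 equiv)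
Product: 13 methyl 5-acetyl-3,4-bis(1-tosylindol-3-yl)-1-[2-(trimethylsilyl)ethoxymethyl]pyrrole-2-carboxylate, via bis(3-hydroxy-1-tosylindolin-3-yl)pyrrole diol 12 (not isolated)
Conditions: CsF (6 equiv), MeCN, rt → 50 °C; then TsOH·H2O (cat.), CH2Cl2, rt
Reagents that add atoms: none
Why: Fluoride-induced 1,2-elimination of 11 releases benzyne, each sulfonamide (deprotonated by CsF) adds through nitrogen to make N1–C7a, and the ortho aryl anion thus generated attacks the ketone of its own arm to make C3–C3a; the tertiary 3-hydroxyindolines of 12 then lose water under acid catalysis (E1, driven by aromatization) to give the N-tosylindoles. The closest known reaction type is the aryne annulation of N-sulfonyl α-amino ketones to 3-hydroxyindolines and indoles, the same N-arylation/carbonyl-trapping cascade that 2-aminoaryl ketones undergo. Each of the two five-membered rings closes by 5-exo-trig addition of the aryl anion to a C=O group. The carbinol centres of 12 form without control and are erased by the dehydration, so no stereocentre has to be set. The step needs nitrogen to react before carbon, the aryl anion to choose its own ketone over the acetyl, ester and neighbouring ketone, and one aryne per arm. These are secured because the sulfonamide N–H is the only site acidic enough for CsF, the 5-exo trap outruns the seven- and eight-membered alternatives, the nitrogen is tertiary after one arylation, SEM masks the pyrrole nitrogen, and symmetrical benzyne raises no regiochemical question.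

Step 9
Reactants: 13 methyl 5-acetyl-3,4-bis(1-tosylindol-3-yl)-1-[2-(trimethylsilyl)ethoxymethyl]pyrrole-2-carboxylate
Product: 14 methyl 5-acetyl-3,4-bis(1H-indol-3-yl)-1H-pyrrole-2-carboxylate (CNP0281950.0)
Conditions: Bu4NF (1 M in THF, excess), THF, 65 °C; aq NH4Cl
Reagents that add atoms: none
Why: Fluoride-mediated global deprotection, in which fluoride attacks sulfur of the two indole N-tosyl groups (desulfonylation) and silicon of the SEM group (β-elimination to ethene, then loss of formaldehyde), while the pyrrolide and indolide anions formed should shield the acetyl and ester groups from enolization and hydrolysis until the quench.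

Compound list
1 | methyl 1H-pyrrole-2-carboxylate | COC(=O)c1ccc[nH]1 | starting material
2 | methyl 5-acetyl-1H-pyrrole-2-carboxylate | COC(=O)c1ccc(C(C)=O)[nH]1 | intermediate
3 | methyl 5-acetyl-3,4-dibromo-1H-pyrrole-2-carboxylate | COC(=O)c1[nH]c(C(C)=O)c(Br)c1Br | intermediate
4 | methyl 5-acetyl-3,4-dibromo-1-[2-(trimethylsilyl)ethoxymethyl]pyrrole-2-carboxylate | COC(=O)c1n(COCC[Si](C)(C)C)c(C(C)=O)c(Br)c1Br | intermediate
5 | tributyl(1-ethoxyvinyl)stannane | CCOC(=C)[Sn](CCCC)(CCCC)CCCC | starting material
6 | methyl 5-acetyl-3,4-bis(1-ethoxyvinyl)-1-[2-(trimethylsilyl)ethoxymethyl]pyrrole-2-carboxylate | COC(=O)c1n(COCC[Si](C)(C)C)c(C(C)=O)c(C(=C)OCC)c1C(=C)OCC | intermediate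
7 | methyl 5-acetyl-3,4-bis(bromoacetyl)-1-[2-(trimethylsilyl)ethoxymethyl]pyrrole-2-carboxylate | COC(=O)c1n(COCC[Si](C)(C)C)c(C(C)=O)c(C(=O)CBr)c1C(=O)CBr | intermediate
8 | tert-butyl tosylcarbamate (N-Boc-4-methylbenzenesulfonamide) | Cc1ccc(S(=O)(=O)NC(=O)OC(C)(C)C)cc1 | starting material
9 | methyl 5-acetyl-3,4-bis[N-(tert-butoxycarbonyl)-N-(4-methylphenylsulfonyl)glycyl]-1-[2-(trimethylsilyl)ethoxymethyl]pyrrole-2-carboxylate | COC(=O)c1n(COCC[Si](C)(C)C)c(C(C)=O)c(C(=O)CN(C(=O)OC(C)(C)C)S(=O)(=O)c2ccc(C)cc2)c1C(=O)CN(C(=O)OC(C)(C)C)S(=O)(=O)c1ccc(C)cc1 | intermediate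
10 | methyl 5-acetyl-3,4-bis[N-(4-methylphenylsulfonyl)glycyl]-1-[2-(trimethylsilyl)ethoxymethyl]pyrrole-2-carboxylate | COC(=O)c1n(COCC[Si](C)(C)C)c(C(C)=O)c(C(=O)CNS(=O)(=O)c2ccc(C)cc2)c1C(=O)CNS(=O)(=O)c1ccc(C)cc1 | intermediate
11 | 2-(trimethylsilyl)phenyl trifluoromethanesulfonate | C[Si](C)(C)c1ccccc1OS(=O)(=O)C(F)(F)F | starting material
12 | methyl 5-acetyl-3,4-bis(3-hydroxy-1-tosylindolin-3-yl)-1-[2-(trimethylsilyl)ethoxymethyl]pyrrole-2-carboxylate (not isolated; diastereomer mixture at the two carbinol carbons, configuration undefined) | COC(=O)c1n(COCC[Si](C)(C)C)c(C(C)=O)c(C2(O)CN(S(=O)(=O)c3ccc(C)cc3)c3ccccc32)c1C1(O)CN(S(=O)(=O)c2ccc(C)cc2)c2ccccc21 | intermediate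
13 | methyl 5-acetyl-3,4-bis(1-tosylindol-3-yl)-1-[2-(trimethylsilyl)ethoxymethyl]pyrrole-2-carboxylate | COC(=O)c1n(COCC[Si](C)(C)C)c(C(C)=O)c(-c2cn(S(=O)(=O)c3ccc(C)cc3)c3ccccc23)c1-c1cn(S(=O)(=O)c2ccc(C)cc2)c2ccccc12 | intermediate
14 | methyl 5-acetyl-3,4-bis(1H-indol-3-yl)-1H-pyrrole-2-carboxylate | COC(=O)c1[nH]c(C(C)=O)c(-c2c[nH]c3ccccc23)c1-c1c[nH]c2ccccc12 | target

Total step count: 9. Longest linear sequence: 9 steps (1 → 14).

Steps most likely to fail

Step 8. After N-arylation the aryl anion may be protonated before it reaches the hindered ketone. The second arm may also stall once a bulky hydroxyindoline sits next to it, leaving mono-annulated or merely N-phenylated material. The fallback brings the indoles in preformed: it sets out from 4 and couples it twice with purchased (1-tosylindol-3-yl)boronic acid in a Suzuki–Miyaura reaction (Pd(OAc)2, SPhos, K3PO4, 1,4-dioxane–H2O, 90 °C). This should give the bis(N-tosylindolyl)pyrrole directly, so the route is rejoined at 13; the fallback makes no compound outside the list (F0).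

Step 4. The second coupling, at a bromide flanked by the new ethoxyvinyl group and a carbonyl substituent, may be slow, so that protodebromination or premature hydrolysis of the enol ether competes. The fallback changes both the halide and the coupling partner and sets out from 2. Iodination (NIS, cat. CF3CO2H, MeCN) should give methyl 5-acetyl-3,4-diiodo-1H-pyrrole-2-carboxylate F1. SEM protection (NaH, SEMCl, DMF) should give methyl 5-acetyl-3,4-diiodo-1-[2-(trimethylsilyl)ethoxymethyl]pyrrole-2-carboxylate F2. A twofold Suzuki–Miyaura coupling with purchased 2-(1-ethoxyvinyl)-4,4,5,5-tetramethyl-1,3,2-dioxaborolane (Pd(OAc)2, SPhos, K3PO4, 1,4-dioxane–H2O, 80 °C) then returns to the route at 6.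

Step 1. Positional selectivity may be poor, with acylation at C4 competing with the desired attack at C5. The fallback sets out from 1 and uses the Vilsmeier–Haack formylation (POCl3, DMF, ClCH2CH2Cl, then aq NaOAc), which favours C5 and should give methyl 5-formyl-1H-pyrrole-2-carboxylate F3, purified from the minor 4-formyl isomer by crystallization. Addition of MeMgBr (2.2 equiv, THF, −78 → 0 °C; the first equivalent deprotonates N–H) should give racemic methyl 5-(1-hydroxyethyl)-1H-pyrrole-2-carboxylate F4. Oxidation of this pyrrolyl carbinol with MnO2 in CH2Cl2 comes back to the route at 2.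

Further compounds
F0 | step 8 | none | none
F1 | step 4 | methyl 5-acetyl-3,4-diiodo-1H-pyrrole-2-carboxylate | COC(=O)c1[nH]c(C(C)=O)c(I)c1I
F2 | step 4 | methyl 5-acetyl-3,4-diiodo-1-[2-(trimethylsilyl)ethoxymethyl]pyrrole-2-carboxylate | COC(=O)c1n(COCC[Si](C)(C)C)c(C(C)=O)c(I)c1I
F3 | step 1 | methyl 5-formyl-1H-pyrrole-2-carboxylate | COC(=O)c1ccc(C=O)[nH]1
F4 | step 1 | methyl 5-(1-hydroxyethyl)-1H-pyrrole-2-carboxylate (racemic) | COC(=O)c1ccc(C(C)O)[nH]1
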